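(All constants belong to no real substance.)

- Slowness sits in X → L: at 70 °C its life of 20.4 min is longer than the 3.31 min of J → Q, so in elm Q is present early and free L arrives late.

| flask | J | X | Z | temperature | time | remark |
|---|---|---|---|---|---|---|
| elm | 20 mM | 40.0 mM | 20.0 mM | 70 °C | 50 min |  |
| birch | 20 mM | 40.0 mM | 20.0 mM |  | 50 min | at 70 °C until 40 min, from then on at 100 °C |
| maple | 20 mM | 40.0 mM | 20.0 mM | 100 °C | 50 min |  |

    L + Z → L.Z (k1 = 0.982 /M/min, Ea1 = 49.0 kJ/mol)
    Q + L ⇌ Q.L (K2 = 44.0 /M, k2 = 6.67 /M/min, Ea2 = 46.0 kJ/mol, ΔH2 = −35.0 kJ/mol)
    X → L (k3 = 0.0489 /min, Ea3 = 100 kJ/mol)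
    J → Q (k4 = 0.302 /min, Ea4 = 103 kJ/mol)
    (constants at 70 °C)

- the constants hold at 70 °C; other temperatures follow from the activation energies and enthalpies

1. the flask that comes out highest in amount of Q.L, in percent of the J charged, or "all alike" when all lie within 1.5 percentage points (elm / birch / maple / all alike)
2. Q.L at the end, in percent of the J charged, elm
3. Q.L at the end, in percent of the J charged, birch
4. Q.L at the end, in percent of the J charged, maple

- Main step first, in elm. The back step of Q.L has a life of 6.60 min, shorter than the 50 min run, so Q and Q.L can be taken as equilibrated at the closing [L].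
- 22.7 mM is the binding midpoint, the [L] at which [Q] and [Q.L] are equal. The bound share of Q is then [L]/([L] + midpoint).
- Now the supply. In elm X delivers 91.3% of its charge, which is 36.5 mM of L.
- With Z set aside and half of J bound, free [L] is 26.5 mM. The share comes to 53.9%, near that assumption.
- Now Z. At frozen [L], its loss is pseudo-first-order. Trying half of the delivered L free, 18.3 mM, Z is reckoned to take 11.8 mM and Q.L to hold 8.91 mM.
- The balance then leaves 15.8 mM, so the frozen value is taken between the two, at 17.0 mM. The elm reckoning is 42.8%.
- Now heat. At 100 °C the midpoint rises to 60.9 mM, and the back life falls to 0.673 min. Other steps are scaled from the factor 18 of J → Q by their activation energies, so X has a life of 1.22 min.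
- In maple, X is therefore taken as fully delivered. With the whole charge of Z counted off, the balance gives [L] of 15.9 mM, and at that frozen [L] Z is reckoned down to 4.51% of its charge. The maple share is 20.7%.
- Birch is taken to end on the hot midpoint, since 0.673 min is shorter than its hot 10.0 min. With [L] frozen at the elm value for the cool minutes, and in the hot minutes at a value equal in size to the Z charge of 20.0 mM, Z is reckoned to keep 23.5% of its charge.
- The X charge, taken as fully delivered in birch, then leaves 24.7 mM of L to share between free L and Q.L, which gives [L] of 19.8 mM and a birch share of 24.5%. In this reckoning elm stands higher than birch and maple.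
- The forecast names elm, with 44% for elm, 25% for birch and 21% for maple. Its ground: “Q.L is a reversible exothermic adduct that stays close to equilibrium”.
- The simulation puts elm highest, with 43.9% in elm, 25.0% in birch and 21.1% in maple, and the forecast stands within tolerance. In elm, [L] reads 15.8 mM at 25.0 min and 17.8 mM at 50.0 min. The midpoint turns that closing reading into a share of 44.0%, set beside the Q.L computed for elm.
- A neighbour of elm is charged with 160 mM of X and receives 146 mM of L. Taking off the whole charges of Z and J leaves [L] of 106 mM, and the midpoint gives a share of 82.4%. The computed flask ends at 82.8%, with [L] at 110 mM.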